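**Retrosynthetic overview**

1. Numbering used below (germacrane type): ring carbons C1–C10; C4 carries C15H2–O–isovaleryl, C6 the lactone oxygen, C7 the lactone carbon C11 (C12 carbonyl, C13 exo-methylene), C9 the acetoxy group, C10 the methyl; C1=C10 is cis and C4=C5 trans within the ring.
2. Key disconnection: the two bonds that hold the acrylate unit on the carbocycle, O–C6 and C11–C7. The enabling feature is that C6 is allylic to the ring C4=C5 bond, so the cis-fused γ-lactone is the 1,2-adduct of 2-bromoacrylic acid across the cis C6=C7 bond of a ring 1,3-diene (C4=C5–C6=C7), formed through a π-allylpalladium unit C4–C5–C6. The precursor is monocyclic trienol 16 with a single stereocentre.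
3. C9 is set as 9R by CBS reduction of macrocyclic enone 15, is used to steer the face of the annulation, and is inverted to the 9S acetate by a final Mitsunobu reaction with acetic acid.
4. The ten-membered ring is closed at C9–C10 by a Nozaki–Hiyama–Kishi reaction of acyclic iodo aldehyde 13. Its three alkene geometries are fixed before cyclisation: C4=C5 by copper-catalysed anti-carbomagnesiation/iodination of propargyl alcohol, C6=C7 by Sonogashira coupling and cis semi-reduction, C1=C10 by Stork–Zhao iodo-olefination.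
5. Order of ring formation: ten-membered carbocycle (step 9), then γ-lactone (step 12).

Key step: step 12

Assumption: silyl ether 7 is taken as a purchasable compound, and the isovalerate installed in step 2 is kept as the protecting group of the C15 hydroxyl for the whole route.

**Route**

Step 1
Reactants: 1 prop-2-yn-1-ol; 2 2-(2-bromoethyl)-1,3-dioxolane
Product: 5 (Z)-2-[2-(1,3-dioxolan-2-yl)ethyl]-3-iodoprop-2-en-1-ol, via Grignard reagent 3 (not isolated), via chelated alkenylmagnesium alkoxide 4 (not isolated)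
Conditions: 2 (2.6 equiv), Mg, THF, 25 °C; then 1, CuI (10 mol %), THF, −10 to 23 °C; then I2, −10 °C; aq. NH4Cl
Reagents that add atoms: iodine, II
Why: Copper-catalysed anti-carbomagnesiation of the propargylic alkoxide (Duboudin reaction) puts the alkyl group on the internal alkyne carbon and holds magnesium on the terminal carbon cis to the CH2O group in a five-membered chelate, so iodinolysis with retention should give only the Z iodide, which fixes the ring-trans C4=C5 geometry.

Step 2
Reactants: 5 (Z)-2-[2-(1,3-dioxolan-2-yl)ethyl]-3-iodoprop-2-en-1-ol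
Product: 6 (Z)-2-[2-(1,3-dioxolan-2-yl)ethyl]-3-iodoprop-2-en-1-yl 3-methylbutanoate
Conditions: 3-methylbutanoyl chloride, pyridine, DMAP (cat.), CH2Cl2, 0 °C
Reagents that add atoms: 3-methylbutanoyl chloride, CC(C)CC(Cl)=O
Why: Acylation of the primary allylic alcohol (nucleophilic catalysis by DMAP) installs the isovalerate of the target early, where it also protects this hydroxyl; no stereocentre is formed.

Step 3
Reactants: 6 (Z)-2-[2-(1,3-dioxolan-2-yl)ethyl]-3-iodoprop-2-en-1-yl 3-methylbutanoate; 7 tert-butyl(but-3-yn-1-yloxy)diphenylsilane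
Product: 8 (Z)-7-[(tert-butyldiphenylsilyl)oxy]-2-[2-(1,3-dioxolan-2-yl)ethyl]hept-2-en-4-yn-1-yl 3-methylbutanoate
Conditions: PdCl2(PPh3)2 (3 mol %), CuI (6 mol %), Et3N, THF, 23 °C
Reagents that add atoms: none
Why: Sonogashira coupling of the alkenyl iodide proceeds with retention of the alkene geometry, and at room temperature oxidative addition into the C–I bond should be much faster than ionisation of the allylic ester.

Step 4
Reactants: 8 (Z)-7-[(tert-butyldiphenylsilyl)oxy]-2-[2-(1,3-dioxolan-2-yl)ethyl]hept-2-en-4-yn-1-yl 3-methylbutanoate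
Product: 9 (2Z,4Z)-7-[(tert-butyldiphenylsilyl)oxy]-2-[2-(1,3-dioxolan-2-yl)ethyl]hepta-2,4-dien-1-yl 3-methylbutanoate
Conditions: Zn dust activated with Cu(OAc)2 and AgNO3, MeOH/H2O/THF, 40 °C
Reagents that add atoms: none
Why: Boland reduction adds hydrogen cis to the triple bond of a conjugated enyne only, which should give the cis C6=C7 bond without over-reduction and without touching ester, acetal or silyl ether.

Step 5
Reactants: 9 (2Z,4Z)-7-[(tert-butyldiphenylsilyl)oxy]-2-[2-(1,3-dioxolan-2-yl)ethyl]hepta-2,4-dien-1-yl 3-methylbutanoate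
Product: 10 (2Z,4Z)-7-[(tert-butyldiphenylsilyl)oxy]-2-(3-oxopropyl)hepta-2,4-dien-1-yl 3-methylbutanoate
Conditions: 1 M aq. HCl, THF, 23 °C
Reagents that add atoms: water, O
Why: Acid-catalysed acetal hydrolysis unmasks the C1 aldehyde, while the tert-butyldiphenylsilyl ether, the ester and the diene tolerate dilute acid at room temperature.

Step 6
Reactants: 10 (2Z,4Z)-7-[(tert-butyldiphenylsilyl)oxy]-2-(3-oxopropyl)hepta-2,4-dien-1-yl 3-methylbutanoate
Product: 11 (2Z,4Z)-7-[(tert-butyldiphenylsilyl)oxy]-2-[(3Z)-4-iodopent-3-en-1-yl]hepta-2,4-dien-1-yl 3-methylbutanoate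
Conditions: EtPPh3I, n-BuLi, THF, 0 °C; I2, −78 °C; NaN(SiMe3)2, −20 °C; then 10, −78 to −20 °C
Reagents that add atoms: (1-iodoethylidene)triphenylphosphorane, CC(I)=P(c1ccccc1)(c1ccccc1)c1ccccc1, made in the flask from ethyltriphenylphosphonium iodide, CC[P+](c1ccccc1)(c1ccccc1)c1ccccc1.[I-], and iodine, II
Why: Stork–Zhao-type Wittig olefination with the α-iodo ylide is kinetically Z-selective (iodine cis to the chain), which fixes the later cis C1=C10 ring alkene; the ester is not attacked at low temperature.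

Step 7
Reactants: 11 (2Z,4Z)-7-[(tert-butyldiphenylsilyl)oxy]-2-[(3Z)-4-iodopent-3-en-1-yl]hepta-2,4-dien-1-yl 3-methylbutanoate
Product: 12 (2Z,4Z)-7-hydroxy-2-[(3Z)-4-iodopent-3-en-1-yl]hepta-2,4-dien-1-yl 3-methylbutanoate
Conditions: HF·pyridine, pyridine, THF, 0 to 23 °C
Reagents that add atoms: none
Why: Fluoride-driven desilylation (Si–F bond formation) frees the primary alcohol and leaves ester, alkenyl iodide and diene untouched.

Step 8
Reactants: 12 (2Z,4Z)-7-hydroxy-2-[(3Z)-4-iodopent-3-en-1-yl]hepta-2,4-dien-1-yl 3-methylbutanoate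
Product: 13 (2Z,4Z)-2-[(3Z)-4-iodopent-3-en-1-yl]-7-oxohepta-2,4-dien-1-yl 3-methylbutanoate
Conditions: Dess–Martin periodinane, pyridine, CH2Cl2, 0 °C; used crude
Reagents that add atoms: none
Why: Dess–Martin oxidation under buffered, non-basic conditions should give the β,γ-unsaturated aldehyde without migration of the cis double bond into conjugation.

Step 9
Reactants: 13 (2Z,4Z)-2-[(3Z)-4-iodopent-3-en-1-yl]-7-oxohepta-2,4-dien-1-yl 3-methylbutanoate
Product: 14 racemic [(1Z,3Z,7Z)-6-hydroxy-7-methylcyclodeca-1,3,7-trien-1-yl]methyl 3-methylbutanoate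
Conditions: CrCl2 (8 equiv), NiCl2 (1 mol % of CrCl2), DMSO/THF, slow addition of 13 to 2 mM final concentration, 23 °C
Reagents that add atoms: none
Why: Nozaki–Hiyama–Kishi reaction: the alkenylchromium species forms from the iodide with retention of geometry and adds to the aldehyde under high dilution, closing the ten-membered ring at C9–C10; the carbinol forms without control and is corrected in steps 10 and 11.

Step 10
Reactants: 14 racemic [(1Z,3Z,7Z)-6-hydroxy-7-methylcyclodeca-1,3,7-trien-1-yl]methyl 3-methylbutanoate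
Product: 15 [(1Z,3Z,7Z)-7-methyl-6-oxocyclodeca-1,3,7-trien-1-yl]methyl 3-methylbutanoate
Conditions: Dess–Martin periodinane, pyridine, CH2Cl2, 0 °C; used at once
Reagents that add atoms: none
Why: Dess–Martin oxidation of the allylic alcohol erases the uncontrolled stereocentre, and the neutral conditions should keep the C8 methylene from enolising into conjugation with the diene.

Step 11
Reactants: 15 [(1Z,3Z,7Z)-7-methyl-6-oxocyclodeca-1,3,7-trien-1-yl]methyl 3-methylbutanoate
Product: 16 [(1Z,3Z,6R,7Z)-6-hydroxy-7-methylcyclodeca-1,3,7-trien-1-yl]methyl 3-methylbutanoate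
Conditions: (S)-2-methyl-CBS-oxazaborolidine (0.5 equiv), catecholborane, toluene, −78 °C
Reagents that add atoms: none
Why: Corey–Bakshi–Shibata reduction: the ketone binds with its larger α-methylalkenyl side (C10) away from the catalyst and, as with alkenyl and aryl ketones, the (S) catalyst should deliver hydride to give the R carbinol at C9 by reagent control; catecholborane at −78 °C does not hydroborate the alkenes.

Step 12
Reactants: 16 [(1Z,3Z,6R,7Z)-6-hydroxy-7-methylcyclodeca-1,3,7-trien-1-yl]methyl 3-methylbutanoate; 17 2-bromoprop-2-enoic acid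
Product: 18 [(3aR,5R,6Z,10Z,11aR)-5-hydroxy-6-methyl-3-methylidene-2-oxo-2,3,3a,4,5,8,9,11a-octahydrocyclodeca[b]furan-10-yl]methyl 3-methylbutanoate
Conditions: Pd(OAc)2 (10 mol %), NaHCO3 (2.5 equiv), n-Bu4NCl (1 equiv), DMF, 60 °C; 17 (1.5 equiv) added slowly
Reagents that add atoms: none
Why: Zerovalent palladium formed in situ inserts into the C–Br bond of 2-bromoacrylate, the alkenylpalladium adds syn across the cis C6=C7 bond with the acrylate α-carbon going to the less substituted diene terminus C7, and the resulting π-allylpalladium over C6–C5–C4 is captured at C6 by the carboxylate held on the palladium face (C–O reductive elimination), which returns zerovalent palladium. The closest known reaction type is the Larock heteroannulation of cyclic 1,3-dienes by aryl or vinylic halides that carry a carboxylic acid. The γ-lactone is closed as a formal [3+2] annulation by O-attack on the proximal allyl terminus (five-membered ring; attack at the distal, fully substituted C4 would need a seven-membered ring), and the allyl unit keeps the C4=C5 geometry because palladium never becomes σ-bonded to C4. C6 and C7 are set together: syn delivery of C11 and O across the cis C6=C7 bond can only give the cis-fused lactone, and the face is expected to be chosen by C9, whose C8–C9 bond stands out of the diene plane with the hydroxyl turned outward, so that palladium adds to the open face on the other side (peripheral attack), which for the 9R carbinol gives 6R,7R. The step needs regioselectivity (monosubstituted terminus C7 against fully substituted C4), site selectivity (the unconjugated trisubstituted C1=C10 bond should not insert) and tolerance of the allylic isovalerate, secured by phosphine-free conditions under which oxidative addition into the C–Br bond should outrun ionisation of the ester.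

Step 13
Reactants: 18 [(3aR,5R,6Z,10Z,11aR)-5-hydroxy-6-methyl-3-methylidene-2-oxo-2,3,3a,4,5,8,9,11a-octahydrocyclodeca[b]furan-10-yl]methyl 3-methylbutanoate
Product: 19 [(3aR,5S,6Z,10Z,11aR)-5-acetyloxy-6-methyl-3-methylidene-2-oxo-2,3,3a,4,5,8,9,11a-octahydrocyclodeca[b]furan-10-yl]methyl 3-methylbutanoate
Conditions: PPh3, DIAD, toluene, 0 °C; then AcOH and 18, 0 to 23 °C
Reagents that add atoms: acetic acid, CC(=O)O
Why: Mitsunobu reaction: the C9 hydroxyl is activated as the oxyphosphonium ion and displaced by acetate in an SN2 process with inversion, which should turn 9R into the 9S acetate in the same operation that installs the acetyl group; pre-forming the PPh3/DIAD adduct keeps free phosphine away from the α-methylene lactone.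

**Compound list**

1 | prop-2-yn-1-ol | C#CCO | starting material
2 | 2-(2-bromoethyl)-1,3-dioxolane | BrCCC1OCCO1 | starting material
3 | [2-(1,3-dioxolan-2-yl)ethyl]magnesium bromide | Br[Mg]CCC1OCCO1 | intermediate
4 | bromomagnesium (Z)-3-(bromomagnesio)-2-[2-(1,3-dioxolan-2-yl)ethyl]prop-2-en-1-olate | Br[Mg]OC/C(CCC1OCCO1)=C\[Mg]Br | intermediate
5 | (Z)-2-[2-(1,3-dioxolan-2-yl)ethyl]-3-iodoprop-2-en-1-ol | OC/C(CCC1OCCO1)=C\I | intermediate
6 | (Z)-2-[2-(1,3-dioxolan-2-yl)ethyl]-3-iodoprop-2-en-1-yl 3-methylbutanoate | CC(C)CC(=O)OC/C(CCC1OCCO1)=C\I | intermediate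
7 | tert-butyl(but-3-yn-1-yloxy)diphenylsilane | C#CCCO[Si](c1ccccc1)(c1ccccc1)C(C)(C)C | starting material
8 | (Z)-7-[(tert-butyldiphenylsilyl)oxy]-2-[2-(1,3-dioxolan-2-yl)ethyl]hept-2-en-4-yn-1-yl 3-methylbutanoate | CC(C)CC(=O)OC/C(CCC1OCCO1)=C\C#CCCO[Si](c1ccccc1)(c1ccccc1)C(C)(C)C | intermediate
9 | (2Z,4Z)-7-[(tert-butyldiphenylsilyl)oxy]-2-[2-(1,3-dioxolan-2-yl)ethyl]hepta-2,4-dien-1-yl 3-methylbutanoate | CC(C)CC(=O)OC/C(CCC1OCCO1)=C\C=C/CCO[Si](c1ccccc1)(c1ccccc1)C(C)(C)C | intermediate
10 | (2Z,4Z)-7-[(tert-butyldiphenylsilyl)oxy]-2-(3-oxopropyl)hepta-2,4-dien-1-yl 3-methylbutanoate | CC(C)CC(=O)OC/C(CCC=O)=C\C=C/CCO[Si](c1ccccc1)(c1ccccc1)C(C)(C)C | intermediate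
11 | (2Z,4Z)-7-[(tert-butyldiphenylsilyl)oxy]-2-[(3Z)-4-iodopent-3-en-1-yl]hepta-2,4-dien-1-yl 3-methylbutanoate | CC(C)CC(=O)OC/C(CC/C=C(/C)I)=C\C=C/CCO[Si](c1ccccc1)(c1ccccc1)C(C)(C)C | intermediate
12 | (2Z,4Z)-7-hydroxy-2-[(3Z)-4-iodopent-3-en-1-yl]hepta-2,4-dien-1-yl 3-methylbutanoate | CC(C)CC(=O)OC/C(CC/C=C(/C)I)=C\C=C/CCO | intermediate
13 | (2Z,4Z)-2-[(3Z)-4-iodopent-3-en-1-yl]-7-oxohepta-2,4-dien-1-yl 3-methylbutanoate | CC(C)CC(=O)OC/C(CC/C=C(/C)I)=C\C=C/CC=O | intermediate
14 | racemic [(1Z,3Z,7Z)-6-hydroxy-7-methylcyclodeca-1,3,7-trien-1-yl]methyl 3-methylbutanoate | CC(C)CC(=O)OC/C1=C\C=C/CC(O)/C(C)=C\CC1 | intermediate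
15 | [(1Z,3Z,7Z)-7-methyl-6-oxocyclodeca-1,3,7-trien-1-yl]methyl 3-methylbutanoate | CC(C)CC(=O)OC/C1=C\C=C/CC(=O)/C(C)=C\CC1 | intermediate
16 | [(1Z,3Z,6R,7Z)-6-hydroxy-7-methylcyclodeca-1,3,7-trien-1-yl]methyl 3-methylbutanoate | CC(C)CC(=O)OC/C1=C\C=C/C[C@@H](O)/C(C)=C\CC1 | intermediate
17 | 2-bromoprop-2-enoic acid | C=C(Br)C(=O)O | starting material
18 | [(3aR,5R,6Z,10Z,11aR)-5-hydroxy-6-methyl-3-methylidene-2-oxo-2,3,3a,4,5,8,9,11a-octahydrocyclodeca[b]furan-10-yl]methyl 3-methylbutanoate | C=C1C(=O)O[C@@H]2/C=C(\COC(=O)CC(C)C)CC/C=C(/C)[C@H](O)C[C@H]12 | intermediate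
19 | [(3aR,5S,6Z,10Z,11aR)-5-acetyloxy-6-methyl-3-methylidene-2-oxo-2,3,3a,4,5,8,9,11a-octahydrocyclodeca[b]furan-10-yl]methyl 3-methylbutanoate | C=C1C(=O)O[C@@H]2/C=C(\COC(=O)CC(C)C)CC/C=C(/C)[C@@H](OC(C)=O)C[C@H]12 | target

**Step count and risks**

Total step count: 13. Longest linear sequence: 13 steps (1 to 19); 2, 7 and 17 enter as purchased partners.

Steps most likely to fail:

1. Step 12. The alkenylpalladium may add to the other face of the C6=C7 bond, or to both faces, if the ten-membered ring reacts through a conformer other than the one assumed; the allylic isovalerate may also be lost by ionisation at zerovalent palladium. Fallback: the C9 centre is carried in its final configuration and no inversion is used. It sets out from ketone 15, which is reduced with the enantiomeric catalyst, (R)-2-methyl-CBS-oxazaborolidine and catecholborane, to the 6S alcohol [(1Z,3Z,6S,7Z)-6-hydroxy-7-methylcyclodeca-1,3,7-trien-1-yl]methyl 3-methylbutanoate F1. Acetylation (Ac2O, pyridine, DMAP) gives the acetate [(1Z,3Z,6S,7Z)-6-acetyloxy-7-methylcyclodeca-1,3,7-trien-1-yl]methyl 3-methylbutanoate F2. The same palladium-catalysed annulation of this C9 epimer with 17 would then take place on the mirror-related face and give 19 directly, where the route is rejoined.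

2. Step 9. Intermolecular coupling to oligomers, or reduction of the C–I bond without C–C bond formation, may outrun the slow closure of the strained ten-membered ring. Fallback: the ring is closed at C1=C10 by olefin metathesis instead. It sets out from aldehyde 10: Wittig methylenation (Ph3PCH3Br, KOt-Bu) gives the terminal alkene (2Z,4Z)-2-(but-3-en-1-yl)-7-[(tert-butyldiphenylsilyl)oxy]hepta-2,4-dien-1-yl 3-methylbutanoate F3. HF·pyridine gives the alcohol (2Z,4Z)-2-(but-3-en-1-yl)-7-hydroxyhepta-2,4-dien-1-yl 3-methylbutanoate F4, and Dess–Martin oxidation gives the aldehyde (2Z,4Z)-2-(but-3-en-1-yl)-7-oxohepta-2,4-dien-1-yl 3-methylbutanoate F5. CH2=C(CH3)MgBr at −78 °C adds to the aldehyde in preference to the ester and gives the racemic carbinol (2Z,4Z)-2-(but-3-en-1-yl)-7-hydroxy-8-methylnona-2,4,8-trien-1-yl 3-methylbutanoate F6. Ring-closing metathesis with the second-generation Grubbs catalyst in dilute solution joins the monosubstituted and the 1,1-disubstituted alkene with loss of ethene, the ring size favouring the cis trisubstituted alkene, and gives 14, where the route is rejoined.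

3. Step 13. Acetate may attack C1 with allylic transposition (SN2′), or elimination to a diene may occur, instead of clean inversion at the hindered ring carbinol. Fallback: inversion by oxidation and reagent-controlled reduction. It sets out from 18: Dess–Martin oxidation gives the enone lactone [(3aR,6Z,10Z,11aR)-6-methyl-3-methylidene-2,5-dioxo-2,3,3a,4,5,8,9,11a-octahydrocyclodeca[b]furan-10-yl]methyl 3-methylbutanoate F7. Reduction with (R)-2-methyl-CBS-oxazaborolidine and catecholborane at −78 °C gives the 5S alcohol [(3aR,5S,6Z,10Z,11aR)-5-hydroxy-6-methyl-3-methylidene-2-oxo-2,3,3a,4,5,8,9,11a-octahydrocyclodeca[b]furan-10-yl]methyl 3-methylbutanoate F8. Acetylation (Ac2O, pyridine, DMAP) gives 19, where the route is rejoined.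

**Further compounds**

F1 | step 12 | [(1Z,3Z,6S,7Z)-6-hydroxy-7-methylcyclodeca-1,3,7-trien-1-yl]methyl 3-methylbutanoate | CC(C)CC(=O)OC/C1=C\C=C/C[C@H](O)/C(C)=C\CC1
F2 | step 12 | [(1Z,3Z,6S,7Z)-6-acetyloxy-7-methylcyclodeca-1,3,7-trien-1-yl]methyl 3-methylbutanoate | CC(C)CC(=O)OC/C1=C\C=C/C[C@H](OC(C)=O)/C(C)=C\CC1
F3 | step 9 | (2Z,4Z)-2-(but-3-en-1-yl)-7-[(tert-butyldiphenylsilyl)oxy]hepta-2,4-dien-1-yl 3-methylbutanoate | CC(C)CC(=O)OC/C(CCC=C)=C\C=C/CCO[Si](c1ccccc1)(c1ccccc1)C(C)(C)C
F4 | step 9 | (2Z,4Z)-2-(but-3-en-1-yl)-7-hydroxyhepta-2,4-dien-1-yl 3-methylbutanoate | CC(C)CC(=O)OC/C(CCC=C)=C\C=C/CCO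
F5 | step 9 | (2Z,4Z)-2-(but-3-en-1-yl)-7-oxohepta-2,4-dien-1-yl 3-methylbutanoate | CC(C)CC(=O)OC/C(CCC=C)=C\C=C/CC=O
F6 | step 9 | (2Z,4Z)-2-(but-3-en-1-yl)-7-hydroxy-8-methylnona-2,4,8-trien-1-yl 3-methylbutanoate | CC(C)CC(=O)OC/C(CCC=C)=C\C=C/CC(O)C(C)=C
F7 | step 13 | [(3aR,6Z,10Z,11aR)-6-methyl-3-methylidene-2,5-dioxo-2,3,3a,4,5,8,9,11a-octahydrocyclodeca[b]furan-10-yl]methyl 3-methylbutanoate | C=C1C(=O)O[C@@H]2/C=C(\COC(=O)CC(C)C)CC/C=C(/C)C(=O)C[C@H]12
F8 | step 13 | [(3aR,5S,6Z,10Z,11aR)-5-hydroxy-6-methyl-3-methylidene-2-oxo-2,3,3a,4,5,8,9,11a-octahydrocyclodeca[b]furan-10-yl]methyl 3-methylbutanoate | C=C1C(=O)O[C@@H]2/C=C(\COC(=O)CC(C)C)CC/C=C(/C)[C@@H](O)C[C@H]12
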